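## Analysis of the target

Compound 16 is an open-chain bis(bibenzyl). It has four benzene rings: ring A (4-hydroxyphenyl), ring B (1,3,5-trisubstituted, with OMe on C1, the ethylene bridge on C3 and the aryloxy oxygen on C5), ring C (a para-phenylene) and ring D (a 2-hydroxy-4-methoxy-6-alkylbenzoic acid). They are joined by a CH2–CH2 bridge between rings A and B, an ether oxygen between rings B and C, and a second CH2–CH2 bridge between rings C and D. The molecule has no stereocentre and no ring fusion, so nothing has to be controlled in relative or absolute configuration. The sensitive part is ring D: a salicylic acid with a para methoxy group decarboxylates under hot acid, and the free phenols are open to oxidation, so acid and phenols should be unveiled last under neutral, cold conditions. The difficulty is one of differentiation and connectivity. Two phenols must end free and two methylated, ring B carries three different meta-related substituents that cannot be installed by simple substitution logic, and two saturated two-carbon bridges must be made without unselective stilbene chemistry. The strategy rests on the A–B bridge: its two methylene carbons are bonded to C1 of ring A at one end and to C3 of ring B at the other. This is exactly the pattern a vinyl boron unit gives when an aryl group migrates onto its boron-bearing carbon and an aryl electrophile is joined to its terminal carbon.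

## Retrosynthetic reasoning

16 back to 15 and 14. The two phenols and the acid are masked until the end. Both phenols are carried as benzyl ethers, so one hydrogenolysis of acid 15 releases them under neutral conditions at room temperature. The acid is carried as the methyl ester 14 and is saponified while the ortho oxygen is still benzylated, because the carboxylate of a 2-alkoxybenzoate is not at risk of decarboxylation in base.

14 back to 13. The benzylic C–H on the ring A side of the A–B bridge is traced back to a C–B bond. Benzylic boronate 13 is the direct product of a conjunctive coupling, and its stereocentre vanishes on protodeboronation, so no enantiocontrol is demanded of the key step.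

13 back to 8, 10 and 11. Two bonds are cut at once: C1 of ring A to the bridge carbon that carries boron, and the other bridge carbon to C3 of ring B. The cut is placed here because ring A is the simplest aryl group in the molecule and can be an aryllithium (11), while everything base-sensitive (the ester) sits in the electrophile, aryl triflate 8. The two-carbon bridge comes from vinylboronate 10. The forward reaction must make the ate complex 12 from 11 and 10, then have an aryl–palladium species from 8 induce the 1,2-shift of the ring A aryl and couple at the terminal carbon. The gain is full convergence: the whole ring B–C–D portion meets ring A in one operation.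

8 back to 7, then 5 and 6. The triflate is made from phenol 7, and 7 by cutting the ether C–O bond on the ring C side. That leaves ring B as the symmetric, purchasable 5-methoxyresorcinol 6 and ring C as aryl bromide 5. Cutting on the ring B side would need a differentiated 3,5-dioxygenated aryl halide, which is not an article of commerce. The forward reaction is a copper-catalysed mono-arylation of 6; the second hydroxyl of 6 is then already in place as the handle for the triflate.

5 back to 2 and 3, and 2 back to 1. The C–D bridge is cut between its two methylene carbons. The carbon on ring D is the methyl group of toluate 2 and is acidified by the ortho ester; the other is the benzylic bromide carbon of 3. This uses ring D as bought, with its oxygen pattern complete (1). The only preparation is benzylation of the phenol of 1 to give 2, which also sets up the final deprotection.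

11 back to 9. The aryllithium is made in the flask from aryl bromide 9 by halogen–metal exchange, directly before it is captured by 10.

## Alternatives that were turned down

Alternative 1: Ring B is not bought but built, by cutting two of its ring bonds. In the forward sense a malonate adds in conjugate fashion to the enone A2, which already carries the ring A arm. The methyl ketone enolate then closes onto one malonate ester (a Claisen condensation) to give the cyclohexane-1,3-dione ester A1 as the trans racemate. Decarboxylation and oxidative aromatisation would follow. In its favour, the chemistry is cheap and robust and the 1,3,5-pattern of ring B is unambiguous. Aromatisation in an alcohol can also deliver the two ring B oxygens already differentiated as one ether and one phenol. On that point it is stronger than the chosen route, which must mono-arylate the symmetric diol 6 under statistical control. Against it, some five steps are spent making a benzene ring that is commercially available as 6, and the two stereocentres of A1 are created only to be erased. The A–B bridge has to be made beforehand by separate carbonyl chemistry to reach A2. The diaryl ether and the whole ring C–D portion are still unsolved after the key step. The sequence is therefore long and linear. The chosen strategy instead buys all four rings and forms both bonds of the A–B bridge in one late, convergent step.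

Alternative 2: Ring D is cut open along its polyketide origin. The open-chain triketo ester A4 would cyclise under mild base by aldol attack of its C2 on the C7 ketone and dehydrate to the resorcylate A3. This mirrors biosynthesis and gives the correct oxygen pattern. The later 4-O-methylation would be selective, because the 2-hydroxyl of A3 is tied up in a hydrogen bond to the ester; that is a real strength. Against it, A4 is a 3,5,7-tricarbonyl compound that enolises, cyclises in more than one mode (lactone against carbocycle) and is hard to prepare with a large aryl arm attached. The arm must already contain the A–B bridge and the diaryl ether, so the key step solves none of the connection problems of the target. Ring D with exactly the required substituents is available as toluate 1, and two easy steps (benzylation and lateral alkylation) do in the chosen route what the aldol route needs a fragile precursor for.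

Alternative 3: Ring B is assembled by a benzannulation. Thermal electrocyclic opening of the cyclobutenone A6, [2+2] capture by the aryl ethynyl ether A7, a second four-electron opening and a six-electron closure would give the phenol A5. In A5 the aryloxy oxygen is meta to a free hydroxyl and the ring A arm sits in the remaining meta position. This is the most elegant answer to the ring B problem: all three substituents are placed by the mechanism, no diaryl ether coupling is needed, and the free hydroxyl is ready for methylation. There it is superior to the statistical arylation of 6. Against it, both partners are multi-step, sensitive compounds: A7 is an ynol ether that must be made and handled with care, and A6 has no short synthesis. The cascade needs prolonged heating. The acetal of A5 must still be converted into the C–D bridge with its own olefination and reduction. The step count is clearly higher. The chosen strategy gives up the programmed regiochemistry of ring B and gains purchasable rings, a short sequence and a key step that does not depend on strained or labile precursors.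

Key step: step 5

## Route

Remark: boronate 13 is drawn as its S enantiomer. The sense of induction follows the hand of the ligand and has no bearing on the achiral target, because the stereocentre is removed in step 6.

Step 1
Reactants: 1 methyl 2-hydroxy-4-methoxy-6-methylbenzoate
Product: 2 methyl 2-(benzyloxy)-4-methoxy-6-methylbenzoate
Conditions: BnBr, K2CO3, DMF, 60 °C
Reagents that add atoms: benzyl bromide, BrCc1ccccc1
Why: Williamson ether synthesis on the only acidic site of 1; the benzyl group masks the phenol for the base chemistry of step 2 and leaves in step 8 together with the ring A benzyl ether.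

Step 2
Reactants: 2 methyl 2-(benzyloxy)-4-methoxy-6-methylbenzoate; 3 4-bromobenzyl bromide
Product: 5 methyl 2-(benzyloxy)-6-[2-(4-bromophenyl)ethyl]-4-methoxybenzoate, via lithiated toluate 4 (not isolated)
Conditions: LiN(iPr)2 (1.1 equiv), THF, −78 °C, 2 added to the base; then 3, −78 °C to −40 °C
Reagents that add atoms: none
Why: Lateral lithiation of an ortho-toluate gives the ester-conjugated benzylic anion 4, which displaces the benzylic bromide of 3 in an SN2 reaction while the aryl bromide is inert to this stabilised anion. Inverse addition at low temperature keeps Claisen-type self-condensation at the hindered ester down.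

Step 3
Reactants: 5 methyl 2-(benzyloxy)-6-[2-(4-bromophenyl)ethyl]-4-methoxybenzoate; 6 5-methoxyresorcinol
Product: 7 methyl 2-(benzyloxy)-6-{2-[4-(3-hydroxy-5-methoxyphenoxy)phenyl]ethyl}-4-methoxybenzoate
Conditions: 6 (3 equiv), CuI (10 mol %), picolinic acid (20 mol %), K3PO4, DMSO, 90 °C
Reagents that add atoms: none
Why: Copper-catalysed Ullmann diaryl ether synthesis of an aryl bromide with a phenol. The excess of symmetric 6 biases the reaction towards mono-arylation and the surplus diol is removed by aqueous washing; the hindered ester and the benzyl ether tolerate the phosphate base.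

Step 4
Reactants: 7 methyl 2-(benzyloxy)-6-{2-[4-(3-hydroxy-5-methoxyphenoxy)phenyl]ethyl}-4-methoxybenzoate
Product: 8 methyl 2-(benzyloxy)-4-methoxy-6-{2-[4-(3-methoxy-5-{[(trifluoromethyl)sulfonyl]oxy}phenoxy)phenyl]ethyl}benzoate
Conditions: Tf2O, pyridine, CH2Cl2, 0 °C
Reagents that add atoms: trifluoromethanesulfonic anhydride, O=S(=O)(OS(=O)(=O)C(F)(F)F)C(F)(F)F
Why: O-sulfonylation of the single free phenol of 7; no other group in the molecule is nucleophilic under these conditions.

Step 5
Reactants: 9 1-(benzyloxy)-4-bromobenzene; 10 vinylboronic acid pinacol ester; 8 methyl 2-(benzyloxy)-4-methoxy-6-{2-[4-(3-methoxy-5-{[(trifluoromethyl)sulfonyl]oxy}phenoxy)phenyl]ethyl}benzoate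
Product: 13 methyl 2-(benzyloxy)-6-{2-[4-(3-{(2S)-2-[4-(benzyloxy)phenyl]-2-(4,4,5,5-tetramethyl-1,3,2-dioxaborolan-2-yl)ethyl}-5-methoxyphenoxy)phenyl]ethyl}-4-methoxybenzoate, via 4-(benzyloxy)phenyllithium 11 (not isolated), via lithium aryl(vinyl)boronate complex 12 (not isolated)
Conditions: 9 (1.4 equiv), t-BuLi (2.8 equiv), Et2O, −78 °C; 10 (1.5 equiv), −78 °C to rt; evaporate; then 8 (1.0 equiv), Pd(OAc)2 (3 mol %), (Rp,Rp)-MandyPhos (3.6 mol %), NaOTf (3 equiv), THF, 60 °C
Reagents that add atoms: none
Why: Bromine–lithium exchange on 9 gives 11, which adds to the vacant boron orbital of 10 to form the four-coordinate boronate 12; the slight excess of 10 ensures that no free organolithium meets the ester of 8. Zerovalent palladium, formed in the flask from Pd(OAc)2 (a divalent palladium source) and the bisphosphine, inserts into the C–OTf bond of 8, and because triflate does not coordinate, the resulting aryl–palladium is cationic and binds the electron-rich alkene of 12. Binding triggers the 1,2-shift of the ring A aryl from boron to the boron-bearing carbon while palladium takes the terminal carbon, and reductive elimination then forms the CH2–ring B bond; this is the known palladium-catalysed conjunctive cross-coupling of vinylboron ate complexes with aryl triflates. No ring is closed. The one new stereocentre, the carbon bearing boron, is set by the alkene face that the chiral ferrocene ligand presents to palladium, and its sense is immaterial since step 6 removes it. The step needs the metallate shift to win over direct Suzuki-type transfer of aryl or vinyl from boron and over beta-hydride elimination; the wide bite angle of the ferrocene bisphosphine speeds reductive elimination, and NaOTf takes up the bromide from the exchange that would otherwise block the cationic palladium site. In the substrates, the 4-benzyloxyphenyl group is electron-rich and migrates readily, the triflate of 8 is flanked by two meta oxygen substituents that act as inductive acceptors and ease oxidative addition, and 8 has no second carbon–halogen or carbon–sulfonate bond.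

Step 6
Reactants: 13 methyl 2-(benzyloxy)-6-{2-[4-(3-{(2S)-2-[4-(benzyloxy)phenyl]-2-(4,4,5,5-tetramethyl-1,3,2-dioxaborolan-2-yl)ethyl}-5-methoxyphenoxy)phenyl]ethyl}-4-methoxybenzoate
Product: 14 methyl 2-(benzyloxy)-6-{2-[4-(3-{2-[4-(benzyloxy)phenyl]ethyl}-5-methoxyphenoxy)phenyl]ethyl}-4-methoxybenzoate
Conditions: Bu4NF·3H2O (3 equiv), toluene, 90 °C
Reagents that add atoms: none
Why: Fluoride-promoted protodeboronation of a benzylic boronic ester: fluoride forms the boron ate complex and water protonates the benzylic carbon as the C–B bond breaks, boron leaving as the hydroxyborolane and fluoride being released again. The only stereocentre of the route disappears here, and any ester hydrolysed on the way is simply carried into step 7.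

Step 7
Reactants: 14 methyl 2-(benzyloxy)-6-{2-[4-(3-{2-[4-(benzyloxy)phenyl]ethyl}-5-methoxyphenoxy)phenyl]ethyl}-4-methoxybenzoate
Product: 15 2-(benzyloxy)-6-{2-[4-(3-{2-[4-(benzyloxy)phenyl]ethyl}-5-methoxyphenoxy)phenyl]ethyl}-4-methoxybenzoic acid
Conditions: KOH, EtOH/H2O, reflux; then 1 M HCl, 0 °C
Reagents that add atoms: potassium hydroxide, [K+].[OH-]
Why: Saponification of a doubly ortho-substituted methyl benzoate, which needs hot concentrated hydroxide but meets only inert aryl ethers elsewhere. The carboxylate is stable in base and cold acidification avoids decarboxylation of the electron-rich acid.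

Step 8
Reactants: 15 2-(benzyloxy)-6-{2-[4-(3-{2-[4-(benzyloxy)phenyl]ethyl}-5-methoxyphenoxy)phenyl]ethyl}-4-methoxybenzoic acid
Product: 16 2-hydroxy-6-{2-[4-(3-[2-(4-hydroxyphenyl)ethyl]-5-methoxyphenoxy)phenyl]ethyl}-4-methoxybenzoic acid (CNP0188714.0)
Conditions: H2 (1 atm), 10% Pd/C, EtOAc/MeOH, rt
Reagents that add atoms: none
Why: Hydrogenolysis of both aryl benzyl ethers over palladium on carbon under neutral conditions at room temperature; the diaryl ether, the methyl ethers and the decarboxylation-prone salicylic acid are not touched.

## Compound list

1 | methyl 2-hydroxy-4-methoxy-6-methylbenzoate | COC(=O)c1c(C)cc(OC)cc1O | starting material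
2 | methyl 2-(benzyloxy)-4-methoxy-6-methylbenzoate | COC(=O)c1c(C)cc(OC)cc1OCc1ccccc1 | intermediate
3 | 4-bromobenzyl bromide | BrCc1ccc(Br)cc1 | starting material
4 | methyl 2-(benzyloxy)-6-(lithiomethyl)-4-methoxybenzoate | [Li]Cc1cc(OC)cc(OCc2ccccc2)c1C(=O)OC | intermediate
5 | methyl 2-(benzyloxy)-6-[2-(4-bromophenyl)ethyl]-4-methoxybenzoate | COC(=O)c1c(OCc2ccccc2)cc(OC)cc1CCc1ccc(Br)cc1 | intermediate
6 | 5-methoxyresorcinol | COc1cc(O)cc(O)c1 | starting material
7 | methyl 2-(benzyloxy)-6-{2-[4-(3-hydroxy-5-methoxyphenoxy)phenyl]ethyl}-4-methoxybenzoate | COC(=O)c1c(OCc2ccccc2)cc(OC)cc1CCc1ccc(Oc2cc(OC)cc(O)c2)cc1 | intermediate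
8 | methyl 2-(benzyloxy)-4-methoxy-6-{2-[4-(3-methoxy-5-{[(trifluoromethyl)sulfonyl]oxy}phenoxy)phenyl]ethyl}benzoate | COC(=O)c1c(OCc2ccccc2)cc(OC)cc1CCc1ccc(Oc2cc(OC)cc(OS(=O)(=O)C(F)(F)F)c2)cc1 | intermediate
9 | 1-(benzyloxy)-4-bromobenzene | Brc1ccc(OCc2ccccc2)cc1 | starting material
10 | vinylboronic acid pinacol ester | C=CB1OC(C)(C)C(C)(C)O1 | starting material
11 | 4-(benzyloxy)phenyllithium | [Li]c1ccc(OCc2ccccc2)cc1 | intermediate
12 | lithium [4-(benzyloxy)phenyl](ethenyl)(pinacolato)borate | [Li+].C=C[B-]1(c2ccc(OCc3ccccc3)cc2)OC(C)(C)C(C)(C)O1 | intermediate
13 | methyl 2-(benzyloxy)-6-{2-[4-(3-{(2S)-2-[4-(benzyloxy)phenyl]-2-(4,4,5,5-tetramethyl-1,3,2-dioxaborolan-2-yl)ethyl}-5-methoxyphenoxy)phenyl]ethyl}-4-methoxybenzoate | COC(=O)c1c(OCc2ccccc2)cc(OC)cc1CCc1ccc(Oc2cc(OC)cc(C[C@H](B3OC(C)(C)C(C)(C)O3)c3ccc(OCc4ccccc4)cc3)c2)cc1 | intermediate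
14 | methyl 2-(benzyloxy)-6-{2-[4-(3-{2-[4-(benzyloxy)phenyl]ethyl}-5-methoxyphenoxy)phenyl]ethyl}-4-methoxybenzoate | COC(=O)c1c(OCc2ccccc2)cc(OC)cc1CCc1ccc(Oc2cc(OC)cc(CCc3ccc(OCc4ccccc4)cc3)c2)cc1 | intermediate
15 | 2-(benzyloxy)-6-{2-[4-(3-{2-[4-(benzyloxy)phenyl]ethyl}-5-methoxyphenoxy)phenyl]ethyl}-4-methoxybenzoic acid | OC(=O)c1c(OCc2ccccc2)cc(OC)cc1CCc1ccc(Oc2cc(OC)cc(CCc3ccc(OCc4ccccc4)cc3)c2)cc1 | intermediate
16 | 2-hydroxy-6-{2-[4-(3-[2-(4-hydroxyphenyl)ethyl]-5-methoxyphenoxy)phenyl]ethyl}-4-methoxybenzoic acid | COc1cc(CCc2ccc(O)cc2)cc(Oc2ccc(CCc3cc(OC)cc(O)c3C(=O)O)cc2)c1 | target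

## Step count and least certain steps

Total: 8 steps. Longest linear sequence: 8 steps (1 to 2 to 5 to 7 to 8 to 13 to 14 to 15 to 16); the ring A piece 9 and the vinylboronate 10 enter in step 5 without steps of their own.

Step 5 (key step). The most likely failure is that the boronate 12 hands its aryl or vinyl group directly to palladium (Suzuki-type transmetallation) instead of undergoing the 1,2-shift. This is favoured if bromide from the exchange occupies the cationic palladium site despite the NaOTf. Incomplete exchange or protonation of 12 during the solvent change would lower conversion further. Fallback: the A–B bridge would be made by a Sonogashira coupling instead. Triflate 8 and purchased 1-(benzyloxy)-4-ethynylbenzene would be coupled with PdCl2(PPh3)2, CuI and Et3N in DMF to give the diaryl alkyne methyl 2-(benzyloxy)-6-{2-[4-(3-{[4-(benzyloxy)phenyl]ethynyl}-5-methoxyphenoxy)phenyl]ethyl}-4-methoxybenzoate F1. Saponification with KOH in aqueous ethanol would give the alkyne acid F2. Hydrogenation over Pd/C would then saturate the triple bond and cleave both benzyl ethers in one operation, so the fallback comes back to the route at 16.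

Step 6. The C–B protonolysis may be slow, because the para benzyloxy group of ring A withdraws stabilisation from the developing negative charge at the benzylic carbon; long heating with wet fluoride could then begin to attack the ester before the boron is gone. Fallback: 13 would be oxidised with NaBO3·4H2O in THF/water, with retention, to the benzylic alcohol methyl 2-(benzyloxy)-6-{2-[4-(3-{(2S)-2-[4-(benzyloxy)phenyl]-2-hydroxyethyl}-5-methoxyphenoxy)phenyl]ethyl}-4-methoxybenzoate F3. Here the same para oxygen is an advantage: ionic deoxygenation with Et3SiH and CF3CO2H in CH2Cl2 at 0 °C passes through a well-stabilised benzylic cation and would return the route to 14.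

Step 3. Arylation of both hydroxyl groups of 6 may compete with mono-arylation, and the electron-neutral bromide 5 may turn over slowly in the copper cycle, so that long heating in basic DMSO starts to erode the ester. Fallback: the polarity of the C–O coupling would be reversed. Miyaura borylation of 5 (B2pin2, PdCl2(dppf), KOAc, dioxane, 80 °C) would give the pinacol boronate F4. Oxidative cleavage of the pinacol with NaIO4 and NH4OAc in aqueous acetone would give the boronic acid F5. A Chan–Lam coupling of F5 with excess 6 (Cu(OAc)2, pyridine, molecular sieves, CH2Cl2, air, room temperature) would deliver 7 under much milder conditions.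

Step 2. Proton transfer between the lithiated toluate 4 and the product may lead to a second benzylation, and addition of 4 to the ester of unreacted 2 (Claisen-type self-condensation) may consume material. Fallback: the electrophilic ester would be removed before the anion is made. Toluate 2 would be saponified to 2-(benzyloxy)-4-methoxy-6-methylbenzoic acid F6. Double deprotonation with LiN(iPr)2 (2.2 equiv) in THF and alkylation with 3 would give 2-(benzyloxy)-6-[2-(4-bromophenyl)ethyl]-4-methoxybenzoic acid F7. Methylation with MeI and K2CO3 in DMF would return the route to 5.

## Further compounds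

F1 | step 5 | methyl 2-(benzyloxy)-6-{2-[4-(3-{[4-(benzyloxy)phenyl]ethynyl}-5-methoxyphenoxy)phenyl]ethyl}-4-methoxybenzoate | COC(=O)c1c(OCc2ccccc2)cc(OC)cc1CCc1ccc(Oc2cc(OC)cc(C#Cc3ccc(OCc4ccccc4)cc3)c2)cc1
F2 | step 5 | 2-(benzyloxy)-6-{2-[4-(3-{[4-(benzyloxy)phenyl]ethynyl}-5-methoxyphenoxy)phenyl]ethyl}-4-methoxybenzoic acid | OC(=O)c1c(OCc2ccccc2)cc(OC)cc1CCc1ccc(Oc2cc(OC)cc(C#Cc3ccc(OCc4ccccc4)cc3)c2)cc1
F3 | step 6 | methyl 2-(benzyloxy)-6-{2-[4-(3-{(2S)-2-[4-(benzyloxy)phenyl]-2-hydroxyethyl}-5-methoxyphenoxy)phenyl]ethyl}-4-methoxybenzoate | COC(=O)c1c(OCc2ccccc2)cc(OC)cc1CCc1ccc(Oc2cc(OC)cc(C[C@H](O)c3ccc(OCc4ccccc4)cc3)c2)cc1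
F4 | step 3 | methyl 2-(benzyloxy)-4-methoxy-6-{2-[4-(4,4,5,5-tetramethyl-1,3,2-dioxaborolan-2-yl)phenyl]ethyl}benzoate | COC(=O)c1c(OCc2ccccc2)cc(OC)cc1CCc1ccc(B2OC(C)(C)C(C)(C)O2)cc1
F5 | step 3 | (4-{2-[3-(benzyloxy)-5-methoxy-2-(methoxycarbonyl)phenyl]ethyl}phenyl)boronic acid | COC(=O)c1c(OCc2ccccc2)cc(OC)cc1CCc1ccc(B(O)O)cc1
F6 | step 2 | 2-(benzyloxy)-4-methoxy-6-methylbenzoic acid | Cc1cc(OC)cc(OCc2ccccc2)c1C(=O)O
F7 | step 2 | 2-(benzyloxy)-6-[2-(4-bromophenyl)ethyl]-4-methoxybenzoic acid | OC(=O)c1c(OCc2ccccc2)cc(OC)cc1CCc1ccc(Br)cc1
A1 | alternative 1 | methyl trans-6-{2-[4-(benzyloxy)phenyl]ethyl}-2,4-dioxocyclohexane-1-carboxylate (racemic, one enantiomer drawn) | COC(=O)[C@H]1C(=O)CC(=O)C[C@@H]1CCc1ccc(OCc2ccccc2)cc1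
A2 | alternative 1 | (E)-6-[4-(benzyloxy)phenyl]hex-3-en-2-one | CC(=O)/C=C/CCc1ccc(OCc2ccccc2)cc1
A3 | alternative 2 | methyl 6-{2-[4-(3-{2-[4-(benzyloxy)phenyl]ethyl}-5-methoxyphenoxy)phenyl]ethyl}-2,4-dihydroxybenzoate | COC(=O)c1c(O)cc(O)cc1CCc1ccc(Oc2cc(OC)cc(CCc3ccc(OCc4ccccc4)cc3)c2)cc1
A4 | alternative 2 | methyl 9-[4-(3-{2-[4-(benzyloxy)phenyl]ethyl}-5-methoxyphenoxy)phenyl]-3,5,7-trioxononanoate | COC(=O)CC(=O)CC(=O)CC(=O)CCc1ccc(Oc2cc(OC)cc(CCc3ccc(OCc4ccccc4)cc3)c2)cc1
A5 | alternative 3 | 3-{2-[4-(benzyloxy)phenyl]ethyl}-5-[4-(dimethoxymethyl)phenoxy]phenol | Oc1cc(Oc2ccc(C(OC)OC)cc2)cc(CCc2ccc(OCc3ccccc3)cc2)c1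
A6 | alternative 3 | 3-{2-[4-(benzyloxy)phenyl]ethyl}cyclobut-2-en-1-one | O=C1C=C(CCc2ccc(OCc3ccccc3)cc2)C1
A7 | alternative 3 | 1-(dimethoxymethyl)-4-(ethynyloxy)benzene | C#COc1ccc(C(OC)OC)cc1
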